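The heptanone chain is numbered C1 (benzylic CH2 on ring A, the 4-hydroxy-3,5-dimethoxyphenyl ring) to C7 (benzylic CH2 on ring B, the catechol). Because C7 is attached to ring B, the C6–C7 bond is disconnected as a styrene-type C6=C7 alkene, made by ruthenium-catalysed cross-metathesis of a ring B styrene with a ring A hept-6-en-3-one that already carries the C3 ketone. This one operation joins both halves and completes the C1–C7 skeleton. The precursor is 1-[4-(benzyloxy)-3,5-dimethoxyphenyl]hept-6-en-3-one, made from sinapic acid through a Weinreb amide. All phenols travel as benzyl ethers, so one final hydrogenation saturates C6=C7 and frees the three hydroxyl groups.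

Key step: step 6

Remark: the target is achiral, and the geometry of the C6=C7 alkene formed in step 6 is immaterial because step 7 saturates it.

Step 1
Reactants: 1 sinapic acid
Product: 2 3-(4-hydroxy-3,5-dimethoxyphenyl)propanoic acid
Conditions: H2 (1 atm), 10% Pd/C, EtOH, rt
Reagents that add atoms: none
Why: Heterogeneous catalytic hydrogenation reduces the conjugated cinnamic C=C selectively, since the arene, the phenol, the methyl ethers and the carboxylic acid are inert to Pd/C under one atmosphere of hydrogen at room temperature.

Step 2
Reactants: 2 3-(4-hydroxy-3,5-dimethoxyphenyl)propanoic acid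
Product: 3 benzyl 3-[4-(benzyloxy)-3,5-dimethoxyphenyl]propanoate
Conditions: BnBr (2.4 equiv), K2CO3 (3 equiv), DMF, 60 °C
Reagents that add atoms: benzyl bromide, BrCc1ccccc1
Why: Williamson-type SN2 O-alkylation, in which carbonate deprotonates both the carboxylic acid and the phenol flanked by two methoxy groups and benzyl bromide alkylates both oxygens, so the phenol protection and an ester suited to step 3 arise in one operation.

Step 3
Reactants: 3 benzyl 3-[4-(benzyloxy)-3,5-dimethoxyphenyl]propanoate
Product: 4 3-[4-(benzyloxy)-3,5-dimethoxyphenyl]-N-methoxy-N-methylpropanamide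
Conditions: MeNH(OMe)·HCl (1.5 equiv), i-PrMgCl (3.0 equiv), THF, −20 → 0 °C; aq. NH4Cl
Reagents that add atoms: N,O-dimethylhydroxylamine hydrochloride, CNOC.Cl
Why: Direct ester aminolysis by a magnesium amide (Weinreb amide synthesis), in which i-PrMgCl deprotonates the hydroxylamine salt faster than it adds to the ester, the chloromagnesium amide displaces benzyloxide by addition–elimination, and the product amide resists further attack at this temperature while the aryl ethers are untouched.

Step 4
Reactants: 4 3-[4-(benzyloxy)-3,5-dimethoxyphenyl]-N-methoxy-N-methylpropanamide; 5 but-3-enylmagnesium bromide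
Product: 7 1-[4-(benzyloxy)-3,5-dimethoxyphenyl]hept-6-en-3-one, via bromomagnesium hemiaminal chelate 6 (not isolated)
Conditions: 5 (1.5 equiv, THF solution), THF, 0 °C; then 1 M HCl, 0 °C
Reagents that add atoms: none
Why: Weinreb ketone synthesis, in which the Grignard reagent adds once to give the magnesium-chelated tetrahedral adduct 6 that persists until the acidic quench releases the ketone, so no tertiary alcohol should form and the terminal alkene and the ethers are unaffected.

Step 5
Reactants: 8 3,4-bis(benzyloxy)benzaldehyde
Product: 9 3,4-bis(benzyloxy)styrene (1,2-bis(benzyloxy)-4-ethenylbenzene)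
Conditions: Ph3PCH3Br (1.3 equiv), KOt-Bu (1.25 equiv), THF, 0 °C → rt
Reagents that add atoms: methyltriphenylphosphonium bromide, C[P+](c1ccccc1)(c1ccccc1)c1ccccc1.[Br-]
Why: Wittig methylenation, in which the unstabilised ylide Ph3P=CH2 adds to the non-enolisable aromatic aldehyde and the oxaphosphetane collapses to the terminal alkene and Ph3P=O under conditions to which aryl benzyl ethers are inert.

Step 6
Reactants: 7 1-[4-(benzyloxy)-3,5-dimethoxyphenyl]hept-6-en-3-one; 9 3,4-bis(benzyloxy)styrene
Product: 10 (E)-7-[3,4-bis(benzyloxy)phenyl]-1-[4-(benzyloxy)-3,5-dimethoxyphenyl]hept-6-en-3-one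
Conditions: 9 (3 equiv), second-generation Grubbs catalyst (H2IMes)(PCy3)Cl2Ru=CHPh (5 mol%), degassed CH2Cl2 (0.1 M), 40 °C, slow argon sparge
Reagents that add atoms: none
Why: Olefin cross-metathesis by the Chauvin mechanism: loss of PCy3 gives the active ruthenium alkylidene, which takes up the unhindered terminal alkene of 7 by [2+2] cycloaddition and cycloreversion to form the C6 alkylidene, and this adds across the vinyl group of 9 and cycloreverts to release 10, the Ru=CH2 left behind being recycled with loss of ethylene. The closest known reaction type is the ruthenium-carbene cross-metathesis of a styrene with a terminal aliphatic alkene, well established with this catalyst. No ring is closed and no stereocentre is formed; the C6=C7 geometry should be mainly E under thermodynamic control and is erased in step 7. The selectivity needed is cross-coupling over self-metathesis of 7, and it is secured by the threefold excess of 9, by the slow and reversible homodimerisation of the electron-rich styrene (its stilbene can still be opened by the C6 alkylidene), and by sweeping ethylene out of the solution. The C3 carbonyl is insulated from the alkene by the C4 and C5 methylenes and the benzyl ethers are inert to the carbene, so no other site should compete.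

Step 7
Reactants: 10 (E)-7-[3,4-bis(benzyloxy)phenyl]-1-[4-(benzyloxy)-3,5-dimethoxyphenyl]hept-6-en-3-one
Product: 11 7-(3,4-dihydroxyphenyl)-1-(4-hydroxy-3,5-dimethoxyphenyl)heptan-3-one
Conditions: H2 (1 atm), 10% Pd/C, EtOAc–EtOH 1:1, rt; filtration through Celite under argon
Reagents that add atoms: none
Why: Heterogeneous hydrogenation over palladium saturates the styrenyl C6=C7 alkene and hydrogenolyses the three aryl benzyl ethers to toluene, whereas the C3 ketone, an unconjugated dialkyl ketone with no benzylic C–O bond, and the aryl methyl ethers should not be reduced at one atmosphere and room temperature.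

Compound list
1 | sinapic acid, (E)-3-(4-hydroxy-3,5-dimethoxyphenyl)prop-2-enoic acid | COc1cc(/C=C/C(=O)O)cc(OC)c1O | starting material
2 | 3-(4-hydroxy-3,5-dimethoxyphenyl)propanoic acid | COc1cc(CCC(=O)O)cc(OC)c1O | intermediate
3 | benzyl 3-[4-(benzyloxy)-3,5-dimethoxyphenyl]propanoate | COc1cc(CCC(=O)OCc2ccccc2)cc(OC)c1OCc1ccccc1 | intermediate
4 | 3-[4-(benzyloxy)-3,5-dimethoxyphenyl]-N-methoxy-N-methylpropanamide | COc1cc(CCC(=O)N(C)OC)cc(OC)c1OCc1ccccc1 | intermediate
5 | but-3-enylmagnesium bromide | C=CCC[Mg]Br | starting material
6 | bromomagnesium 1-[4-(benzyloxy)-3,5-dimethoxyphenyl]-3-[methoxy(methyl)amino]hept-6-en-3-olate (racemic tetrahedral adduct, magnesium chelated by the N-methoxy oxygen) | C=CCCC(O[Mg]Br)(CCc1cc(OC)c(OCc2ccccc2)c(OC)c1)N(C)OC | intermediate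
7 | 1-[4-(benzyloxy)-3,5-dimethoxyphenyl]hept-6-en-3-one | C=CCCC(=O)CCc1cc(OC)c(OCc2ccccc2)c(OC)c1 | intermediate
8 | 3,4-bis(benzyloxy)benzaldehyde | O=Cc1ccc(OCc2ccccc2)c(OCc2ccccc2)c1 | starting material
9 | 3,4-bis(benzyloxy)styrene (1,2-bis(benzyloxy)-4-ethenylbenzene) | C=Cc1ccc(OCc2ccccc2)c(OCc2ccccc2)c1 | intermediate
10 | (E)-7-[3,4-bis(benzyloxy)phenyl]-1-[4-(benzyloxy)-3,5-dimethoxyphenyl]hept-6-en-3-one | COc1cc(CCC(=O)CC/C=C/c2ccc(OCc3ccccc3)c(OCc3ccccc3)c2)cc(OC)c1OCc1ccccc1 | intermediate
11 | 7-(3,4-dihydroxyphenyl)-1-(4-hydroxy-3,5-dimethoxyphenyl)heptan-3-one | COc1cc(CCC(=O)CCCCc2ccc(O)c(O)c2)cc(OC)c1O | target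

Total step count: 7. Longest linear sequence: 6 steps (steps 1, 2, 3, 4, 6 and 7, from sinapic acid); the styrene branch adds step 5.

Steps most likely to fail

Step 6. Self-metathesis of 7 may outpace the cross-coupling. Ruthenium hydride species formed on catalyst decay may also move the terminal double bond along C4–C7 and give chain-shortened cross products, or the catalyst may die before 7 is consumed. The fallback sets out from 7 and forms the ring B–C7 bond instead of the C6=C7 bond. A Mizoroki–Heck arylation of the terminal alkene of 7 with purchased 4-bromo-1,2-bis(benzyloxy)benzene (Brc1ccc(OCc2ccccc2)c(OCc2ccccc2)c1; Pd(OAc)2, P(o-tol)3, K2CO3, DMF, 110 °C) should give 10 directly, where the route is rejoined. Linear double-bond isomers from the alternative β-hydride elimination need not be separated, because step 7 converges them on 11; the branched 2-aryl isomer would have to be removed by chromatography. This fallback makes no compound outside the compound list (entry F0).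

Step 3. The magnesium amide may displace the benzyl ester too slowly, so that i-PrMgCl adds to the ester or to the product amide, or the N-methoxy amide may lose formaldehyde under the basic conditions. The fallback sets out from 3 and avoids organometallic base. Saponification (LiOH, THF–H2O, rt; then dilute HCl) should give 3-[4-(benzyloxy)-3,5-dimethoxyphenyl]propanoic acid F1. Activation with 1,1'-carbonyldiimidazole in CH2Cl2 at rt should give 1-{3-[4-(benzyloxy)-3,5-dimethoxyphenyl]propanoyl}imidazole F2 (not isolated), and addition of MeNH(OMe)·HCl should then deliver 4, where the route is rejoined.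

Step 7. Hydrogenolysis may stall at partly benzylated phenols if ruthenium or phosphine residues from step 6 poison the palladium surface, so 10 should be passed through silica with a ruthenium scavenger beforehand. Prolonged exposure may begin to reduce the C3 ketone, and the free catechol may oxidise in air during filtration. The fallback sets out from 10 and separates the two events. Homogeneous hydrogenation (H2, 1 atm, RhCl(PPh3)3, toluene–EtOH, rt to 40 °C) should saturate only C6=C7 and give 7-[3,4-bis(benzyloxy)phenyl]-1-[4-(benzyloxy)-3,5-dimethoxyphenyl]heptan-3-one F3. Lewis-acid debenzylation (BCl3, pentamethylbenzene, CH2Cl2, −78 °C; MeOH quench) should then cleave the three aryl benzyl ethers, leaving the aryl methyl ethers and the ketone intact, and arrive at 11.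

Further compounds
F0 | step 6 | none | none
F1 | step 3 | 3-[4-(benzyloxy)-3,5-dimethoxyphenyl]propanoic acid | COc1cc(CCC(=O)O)cc(OC)c1OCc1ccccc1
F2 | step 3 | 1-{3-[4-(benzyloxy)-3,5-dimethoxyphenyl]propanoyl}imidazole | COc1cc(CCC(=O)n2ccnc2)cc(OC)c1OCc1ccccc1
F3 | step 7 | 7-[3,4-bis(benzyloxy)phenyl]-1-[4-(benzyloxy)-3,5-dimethoxyphenyl]heptan-3-one | COc1cc(CCC(=O)CCCCc2ccc(OCc3ccccc3)c(OCc3ccccc3)c2)cc(OC)c1OCc1ccccc1
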